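## Structural features

The target is a eudesmane: two fused six-membered carbocycles, ring A (C1–C5, C10) and ring B (C5–C10), share the C5–C10 bond, with a trisubstituted C5=C6 alkene at the fusion and a quaternary, methyl-bearing C10. Ring A carries two adjacent oxygenated stereocentres, the secondary C3 angelate and the tertiary C4 methyl carbinol. They are cis to each other and on the same face as the C10 methyl, and C4 is allylic to C5=C6. Ring B carries at C7 a methyl acrylate unit (C11=C13, C12 ester) cis to the C10 methyl, and the C7–H is doubly allylic. Fragile groups are the angelate (Z-to-E isomerisation under base or nucleophilic acyl-transfer catalysis), the acrylate (Michael acceptor, prone to slip into conjugation through C7–H) and the tertiary allylic C4 hydroxyl (ionisation). The real difficulty is C4: a fully substituted carbinol whose oxygen lies on the hindered face, 1,3-syn to the angular methyl, where oxidation of a dienolate or alkene would be expected to deliver oxygen from the other face. The key step exploits that C3/C4, at the ketone/carbinol level, is an α-ketol. The C4–C5 bond of a 4-hydroxy-4-methyl-3-ketone in ring A is the bond formed when alkenyl carbon C5 of a 3-acetyl-3-hydroxy cyclopentane shifts from C3 to C4, which enlarges the five-membered ring to ring A and transfers the C3 configuration to C4.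

## Logic of the disconnections

- **21 ⇒ 18 + 19.** The C3–O acyl bond is cut first because the Z-enoate is the most isomerisation-prone group and should be introduced last. This removes the only geometrically labile alkene. The forward acylation must distinguish the secondary from the tertiary hydroxyl and must not pass through an acyl-transfer intermediate that scrambles the Z geometry (hence the non-isolated 20).
- **18 ⇒ 17.** The C3–H bond is cut, revealing a C3 ketone next to the C4 carbinol. One stereocentre disappears and the α-ketol is exposed. The hydride must arrive axially, anti to the axial C4–O bond, to give the alcohol cis to the C4 hydroxyl, and must leave the acrylate untouched.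
- **17 ⇒ 16.** The C4–C5 bond is cut and C3–C5 re-formed on paper (retro α-ketol shift). Ring A contracts to a cyclopentane, C4 becomes an acetyl carbon, and its configuration becomes a consequence of the C3 carbinol. The forward shift needs a free hydroxyl and a chelating Lewis acid so that the oxygens are syn, C5 rather than C2 migrates, and the tertiary allylic C–O bond does not ionise.
- **16 ⇒ 14 (through 15).** The C3–C4 bond is cut to a masked acetyl anion and a ring ketone. The C3 stereocentre is traced to face selection by the C10 methyl. The nucleophile must add 1,2 to the enone, anti to the methyl, faster than it attacks the acrylate or removes the C7 proton.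
- **14 ⇒ 13.** The C5=C6 unsaturation is taken back to a C3=C5 silyl enol ether. Regiochemistry of dehydrogenation is then fixed by the enol ether, since C10 has no hydrogen. The enol ether must be formed as that single regioisomer.
- **13 ⇒ 12.** The C6–C7 bond is cut. One allylsilane conjugate cyclisation then supplies ring B, the C7 stereocentre, the acrylate methylene and the regiodefined enol ether. The forward step needs a chair-like transition state that puts the C7 substituent cis to the angular methyl.
- **12 ⇒ 10 (through 11) ⇒ 9 + 2.** The exocyclic C5=C6 bond is taken back to a β-amino ketone and the C7=C11 bond is cut by olefination. Keeping the reactive methylene ketone masked as the amine removes the Michael acceptor during the phosphonate step. The olefination must be selective for the aldehyde over the ketone.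
- **9 ⇒ 7 (through 8).** The C5–C6 bond is cut to a one-carbon iminium electrophile, and the aldehyde is traced to its acetal. The enol ether supplies the regiochemistry of C6 introduction at the hindered α-carbon. The forward step must not activate the acetal while the enol ether is present.
- **7 ⇒ 3 + 4 (through 5 and 6).** The C9–C10 bond is cut. A catalytic asymmetric conjugate addition creates the quaternary centre, and trapping of the resulting enolate fixes the C3=C5 regiochemistry. The catalyst must control the absolute configuration at C10, from which all other stereocentres follow.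
- **2 ⇒ 1.** The C11–C13 bond is cut by alkylation of the phosphonate carbanion with a silylmethyl electrophile.

## Other disconnections considered

**Alternative 1:** The cut is the C6–C7 bond of a decalin whose ring A is already six-membered. Forward, allylsilane A2 (the cyclohexanone homologue of 12) would cyclise by conjugate Hosomi–Sakurai addition of C7 to the exocyclic C6, giving silyl enol ether A1 with its oxygen at C4.
- In favour: the decalin is formed directly, C7 is set against C10 by the same chair argument, and the enol ether is regiodefined for dehydrogenation to enone A3.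
- Better point: a methyl nucleophile should attack the C4 carbonyl of A3 anti to the angular methyl, which places the hydroxyl on the required face without relying on a chelate.
- Against: C3 carries no oxygen. An α′-oxidation through a kinetic enolate would be needed in a molecule with an acidic doubly allylic C7–H and a base-sensitive acrylate, and the C3/C4 relationship would rest on two unrelated face selections. The methyl addition must also spare the ester.
- Comparison: structurally A1 maps onto the target skeleton while 13 is one carbon short in ring A. Mechanistically the ring-B closure is the same event as step 6 here, so the plans are equal on that point. In step count the alternative saves the ring expansion but spends an oxidation and probably a protection and its removal, so it should be equal or slightly longer.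

**Alternative 2:** The cuts are C5–C10 and C6–C7 of an acyclic precursor. Forward, hydrogen-atom transfer from an iron hydride (Fe(acac)3, PhSiH3) to the 1,1-disubstituted alkene of enyne diol A5 would give the C10 tertiary radical. A 6-exo-dig closure onto the alkyne and a 6-exo-trig closure of the C6 vinyl radical onto C7 would follow, and loss of the sulfonyl radical would leave the acrylate, giving diol A4 (identical with 18).
- In favour: both rings, the quaternary centre, C7 and the acrylate are made in one neutral operation, and the C3/C4 diol can be set earlier with reagent control.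
- Better point: A4 is one acylation from the target, so this is the most step-economic end game, and no Lewis acid touches the tertiary allylic alcohol.
- Against: closure of a tertiary radical onto an alkyne flanked by a fully substituted carbinol carbon must compete with premature reduction. Both C10 and C7 would be created under weak, remote substrate control, whereas the chosen plan sets C10 by a catalyst and C7 by a chair transition state. A5 itself needs a linear synthesis of comparable length.
- Comparison: structurally the alternative reaches the same diol. Mechanistically it trades stepwise polar bond formation for a kinetically controlled cascade. It is shorter on paper after A5 but carries a higher stereochemical risk.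

**Alternative 3:** The cut is the C3–C4 bond. Forward, keto aldehyde A7 would undergo a carbene-catalysed crossed benzoin reaction: the Breslow intermediate of the C3 aldehyde adds to the C4 methyl ketone on C5 and closes ring A, giving ketol A6.
- In favour: the step delivers the same α-ketol pattern as 17 under nearly neutral, catalytic conditions, and C7 could come from the terpene chiral pool.
- Equal or better point: the benzoin addition is reversible, so C4 could settle to the epimer with the hydroxyl axial, which avoids a 1,3-diaxial methyl–methyl contact and is the required one.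
- Against: the acceptor is a conjugated methyl ketone, less electrophilic and open to a competing Stetter addition at C6. A6 carries an isopropenyl group, so C12 must be oxidised late in the presence of other allylic positions and the allylic carbinol. The C10 quaternary centre would have to come from a diastereoselective enolate alkylation.
- Comparison: the ring-forming step is equal to the chosen one in what it installs. Mechanistically it is umpolung catalysis under thermodynamic control against a stereospecific 1,2-shift. It should be longer overall by the late oxidation sequence.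

Key step: step 9

Remark: eudesmane numbering is used for the skeletal atoms of every intermediate. The alkene geometry of 10–12 and the configuration at C5 of 8–11 are immaterial because both are erased later. Re-derivation of the descriptors confirms that the chelated shift needs the 3S carbinol (hydroxyl cis, acetyl trans to the angular methyl) and gives the 8R carbinol of 17.

## Route

Step 1
Reactants: 1 trimethyl phosphonoacetate
Product: 2 methyl 2-(dimethoxyphosphoryl)-3-(trimethylsilyl)propanoate (racemic)
Conditions: NaH, DME, 0 → 20 °C; ICH2SiMe3, 70 °C
Reagents that add atoms: (iodomethyl)trimethylsilane, C[Si](C)(C)CI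
Why: C-alkylation of the stabilised phosphonate carbanion with the silylmethyl iodide is a standard way to β-silyl phosphonoacetates; one equivalent of base limits dialkylation.

Step 2
Reactants: 3 3-methylcyclopent-2-en-1-one; 4 2-(2-bromoethyl)-1,3-dioxolane
Product: 7 {[(3R)-3-[2-(1,3-dioxolan-2-yl)ethyl]-3-methylcyclopent-1-en-1-yl]oxy}trimethylsilane, via Grignard reagent 5 (not isolated), via magnesium enolate 6 (not isolated)
Conditions: Mg, THF, 25 °C; then 3, Cu(OTf)2 (5 mol%), chiral N-mesityl N′-hydroxyalkyl imidazolinium salt (carbene precursor, 7 mol%), Et2O, −30 °C; then Me3SiCl, Et3N, −30 → 20 °C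
Reagents that add atoms: chlorotrimethylsilane, C[Si](C)(C)Cl
Why: Copper-catalysed asymmetric conjugate addition of a Grignard reagent to a β-substituted cyclic enone builds the quaternary centre, with the ligand enantiomer chosen to give 3R. The enolate is formed only towards the new quaternary carbon and O-silylation preserves that regiochemistry.

Step 3
Reactants: 7 silyl enol ether
Product: 9 3-[(1S)-2-[(dimethylamino)methyl]-1-methyl-3-oxocyclopentyl]propanal (both C2 epimers), via Mannich base acetal 8 (not isolated)
Conditions: [Me2N=CH2]Cl, CH2Cl2, 20 °C; then 2 M HCl, THF, 20 °C; NaHCO3 to pH 8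
Reagents that add atoms: N,N-dimethylmethyleneiminium chloride, C=[N+](C)C.[Cl-]; water, O
Why: The preformed iminium salt aminomethylates the silyl enol ether at the carbon next to the quaternary centre (regiospecific Mannich reaction), and the chloride counter-ion gives only Me3SiCl, too weak to activate the acetal. Aqueous acid then hydrolyses the dioxolane while the amine is protected as its ammonium salt.

Step 4
Reactants: 9 amino keto aldehyde; 2 silyl phosphonate
Product: 10 methyl 5-[(1S)-2-[(dimethylamino)methyl]-1-methyl-3-oxocyclopentyl]-2-[(trimethylsilyl)methyl]pent-2-enoate (E/Z mixture)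
Conditions: 2, NaH, THF, 0 °C; then 9, −20 → 20 °C
Reagents that add atoms: none
Why: Horner–Wadsworth–Emmons olefination is selective for the aldehyde over the hindered ketone and gives the 2-(silylmethyl)enoate, an ester-substituted allylsilane. With the methylene ketone still masked as the amine there is no Michael acceptor for the phosphonate anion.

Step 5
Reactants: 10 amino ketone
Product: 12 methyl 5-[(1S)-1-methyl-2-methylidene-3-oxocyclopentyl]-2-[(trimethylsilyl)methyl]pent-2-enoate (E/Z mixture), via methiodide salt 11 (not isolated)
Conditions: MeI, Et2O, 20 °C; then aq. NaHCO3, CH2Cl2, 20 °C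
Reagents that add atoms: none
Why: Quaternisation of the Mannich base followed by mild-base β-elimination of trimethylamine is the classical route to α-methylene ketones. The allylsilane and ester are inert to both reagents.

Step 6
Reactants: 12 methylene ketone
Product: 13 methyl 2-[(5R,7aS)-7a-methyl-3-[(trimethylsilyl)oxy]-2,4,5,6,7,7a-hexahydro-1H-inden-5-yl]prop-2-enoate
Conditions: Me3SiNTf2 (10 mol%, from HNTf2 and allyltrimethylsilane), CH2Cl2, −78 → −40 °C; Et3N quench, non-aqueous work-up
Reagents that add atoms: none
Why: The silyl triflimide silylates the ketone oxygen, the allylsilane γ-carbon C7 attacks the exocyclic C6 (intramolecular Hosomi–Sakurai conjugate addition, 6-endo on the enone), and loss of the silyl group releases the C11=C13 methylene and turns the catalyst over, so the product is the C3=C5 silyl enol ether. A chair transition state with the angular methyl axial and the ester-bearing alkene equatorial should place the C7 substituent cis to the methyl (5R).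

Step 7
Reactants: 13 bicyclic silyl enol ether
Product: 14 methyl 2-[(5R,7aS)-7a-methyl-3-oxo-2,3,5,6,7,7a-hexahydro-1H-inden-5-yl]prop-2-enoate
Conditions: Pd(OAc)2 (1.1 equiv), MeCN, 25 °C
Reagents that add atoms: none
Why: Saegusa–Ito oxidation: the palladium enolate is bound at C5, whose only β-hydrogens are on C6 because C10 is quaternary, so β-hydride elimination can give only the C5=C6 enone.

Step 8
Reactants: 14 hydrindenone
Product: 16 methyl 2-[(3S,5R,7aS)-3-acetyl-3-hydroxy-7a-methyl-2,3,5,6,7,7a-hexahydro-1H-inden-5-yl]prop-2-enoate, via ethoxyvinyl carbinol 15 (not isolated)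
Conditions: CH2=C(OEt)Li (ethyl vinyl ether, t-BuLi, THF, −78 → 0 °C), CeCl3, THF, −78 °C; then 0.5 M HCl, THF, 0 °C
Reagents that add atoms: 1-ethoxyvinyllithium, [Li]C(=C)OCC; water, O
Why: The weakly basic organocerium reagent adds 1,2 to the enone carbonyl faster than it attacks the ester or acrylate or removes the C7 proton. Attack anti to the pseudoaxial angular methyl should give the 3S carbinol (hydroxyl cis to the methyl), and dilute acid hydrolyses the enol ether to the methyl ketone without ionising the carbinol.

Step 9
Reactants: 16 acetyl carbinol
Product: 17 methyl 2-[(2R,4aS,8R)-8-hydroxy-4a,8-dimethyl-7-oxo-2,3,4,4a,5,6,7,8-octahydronaphthalen-2-yl]prop-2-enoate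
Conditions: Et2AlCl (1.5 equiv), CH2Cl2, −78 → 0 °C; aq. Rochelle salt
Reagents that add atoms: none
Why: Et2AlCl deprotonates the tertiary hydroxyl (ethane is lost) and the resulting chloro(ethyl)aluminium alkoxide binds the acetyl oxygen, so a five-membered O–Al–O chelate holds the two oxygens syn and activates the carbonyl carbon C4. In the chelate rotamer that puts the acetyl methyl next to the C2 methylene, the C3–C5 σ bond, backed by the C5=C6 π system, lies parallel to the C4 π* orbital, and C5 shifts suprafacially from C3 to C4 while C3 becomes the ketone. The closest known reaction type is the Lewis-acid α-ketol (acyloin) rearrangement with ring expansion of 1-acylcycloalkanols, as in the D-homoannulation of 17-hydroxy-20-keto steroids. Ring A is closed not by an end-to-end cyclisation but by enlargement of the cyclopentane through a three-centre 1,2-alkenyl shift, driven by relief of five-ring strain. The new stereocentre C4 is controlled by the C3 configuration of 16: with the acetyl group on the face opposite the angular methyl and the oxygens syn, C5 can reach only the carbonyl face that leaves the new hydroxyl cis to the C10 methyl (8R). The step needs regioselectivity for C5 over C2, which the higher migratory aptitude of the alkenyl, more substituted carbon should secure. It also needs chemoselectivity against ionisation of the allylic C–O bond, which the alkoxide form and the adjacent acyl group suppress. Low temperature keeps the non-conjugated ketol from equilibrating further by a methyl shift.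

Step 10
Reactants: 17 ring-expanded ketol
Product: 18 methyl 2-[(2R,4aS,7S,8R)-7,8-dihydroxy-4a,8-dimethyl-2,3,4,4a,5,6,7,8-octahydronaphthalen-2-yl]prop-2-enoate
Conditions: NaBH4, CeCl3·7H2O, MeOH, −78 °C
Reagents that add atoms: none
Why: Luche-type conditions reduce the ketone faster than the acrylate. Axial hydride delivery to C3, anti to the axial C4–O bond (Felkin–Anh) and away from the face crowded by the C4 hydroxyl and angular methyl, should give the equatorial 7S alcohol cis to the tertiary hydroxyl.

Step 11
Reactants: 18 diol; 19 angelic acid [(2Z)-2-methylbut-2-enoic acid]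
Product: 21 methyl 2-[(2R,4aS,7S,8R)-8-hydroxy-4a,8-dimethyl-7-{[(2Z)-2-methylbut-2-enoyl]oxy}-2,3,4,4a,5,6,7,8-octahydronaphthalen-2-yl]prop-2-enoate, via mixed anhydride 20 (not isolated)
Conditions: 19, 2,4,6-trichlorobenzoyl chloride, Et3N, PhMe, 20 °C; then 18, PhMe, 80 °C
Reagents that add atoms: none
Why: Yamaguchi mixed-anhydride esterification without a nucleophilic acyl-transfer catalyst is the established way to make angelates without Z-to-E isomerisation. Only the secondary hydroxyl should be acylated, the tertiary one being too hindered.

## Compound list

1 | trimethyl phosphonoacetate | COC(=O)CP(=O)(OC)OC | starting material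
2 | methyl 2-(dimethoxyphosphoryl)-3-(trimethylsilyl)propanoate | COC(=O)C(C[Si](C)(C)C)P(=O)(OC)OC | intermediate
3 | 3-methylcyclopent-2-en-1-one | CC1=CC(=O)CC1 | starting material
4 | 2-(2-bromoethyl)-1,3-dioxolane | BrCCC1OCCO1 | starting material
5 | [2-(1,3-dioxolan-2-yl)ethyl]magnesium bromide | Br[Mg]CCC1OCCO1 | intermediate
6 | bromomagnesium (3R)-3-[2-(1,3-dioxolan-2-yl)ethyl]-3-methylcyclopent-1-en-1-olate | Br[Mg]OC1=C[C@@](C)(CCC2OCCO2)CC1 | intermediate
7 | {[(3R)-3-[2-(1,3-dioxolan-2-yl)ethyl]-3-methylcyclopent-1-en-1-yl]oxy}trimethylsilane | C[Si](C)(C)OC1=C[C@@](C)(CCC2OCCO2)CC1 | intermediate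
8 | (3S)-2-[(dimethylamino)methyl]-3-[2-(1,3-dioxolan-2-yl)ethyl]-3-methylcyclopentan-1-one | CN(C)CC1C(=O)CC[C@]1(C)CCC2OCCO2 | intermediate
9 | 3-[(1S)-2-[(dimethylamino)methyl]-1-methyl-3-oxocyclopentyl]propanal | CN(C)CC1C(=O)CC[C@]1(C)CCC=O | intermediate
10 | methyl 5-[(1S)-2-[(dimethylamino)methyl]-1-methyl-3-oxocyclopentyl]-2-[(trimethylsilyl)methyl]pent-2-enoate | CN(C)CC1C(=O)CC[C@]1(C)CCC=C(C[Si](C)(C)C)C(=O)OC | intermediate
11 | methyl 5-[(1S)-1-methyl-3-oxo-2-[(trimethylammonio)methyl]cyclopentyl]-2-[(trimethylsilyl)methyl]pent-2-enoate iodide | C[N+](C)(C)CC1C(=O)CC[C@]1(C)CCC=C(C[Si](C)(C)C)C(=O)OC.[I-] | intermediate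
12 | methyl 5-[(1S)-1-methyl-2-methylidene-3-oxocyclopentyl]-2-[(trimethylsilyl)methyl]pent-2-enoate | C=C1C(=O)CC[C@]1(C)CCC=C(C[Si](C)(C)C)C(=O)OC | intermediate
13 | methyl 2-[(5R,7aS)-7a-methyl-3-[(trimethylsilyl)oxy]-2,4,5,6,7,7a-hexahydro-1H-inden-5-yl]prop-2-enoate | C=C(C(=O)OC)[C@H]1CC2=C(O[Si](C)(C)C)CC[C@]2(C)CC1 | intermediate
14 | methyl 2-[(5R,7aS)-7a-methyl-3-oxo-2,3,5,6,7,7a-hexahydro-1H-inden-5-yl]prop-2-enoate | C=C(C(=O)OC)[C@H]1C=C2C(=O)CC[C@]2(C)CC1 | intermediate
15 | methyl 2-[(3S,5R,7aS)-3-(1-ethoxyethenyl)-3-hydroxy-7a-methyl-2,3,5,6,7,7a-hexahydro-1H-inden-5-yl]prop-2-enoate | C=C(C(=O)OC)[C@H]1C=C2[C@](C)(CC[C@@]2(O)C(=C)OCC)CC1 | intermediate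
16 | methyl 2-[(3S,5R,7aS)-3-acetyl-3-hydroxy-7a-methyl-2,3,5,6,7,7a-hexahydro-1H-inden-5-yl]prop-2-enoate | C=C(C(=O)OC)[C@H]1C=C2[C@](C)(CC[C@@]2(O)C(C)=O)CC1 | intermediate
17 | methyl 2-[(2R,4aS,8R)-8-hydroxy-4a,8-dimethyl-7-oxo-2,3,4,4a,5,6,7,8-octahydronaphthalen-2-yl]prop-2-enoate | C=C(C(=O)OC)[C@H]1C=C2[C@](C)(CCC(=O)[C@]2(C)O)CC1 | intermediate
18 | methyl 2-[(2R,4aS,7S,8R)-7,8-dihydroxy-4a,8-dimethyl-2,3,4,4a,5,6,7,8-octahydronaphthalen-2-yl]prop-2-enoate | C=C(C(=O)OC)[C@H]1C=C2[C@](C)(CC[C@H](O)[C@]2(C)O)CC1 | intermediate
19 | angelic acid, (2Z)-2-methylbut-2-enoic acid | C/C=C(/C)C(=O)O | starting material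
20 | (2Z)-2-methylbut-2-enoic 2,4,6-trichlorobenzoic anhydride | C/C=C(/C)C(=O)OC(=O)c1c(Cl)cc(Cl)cc1Cl | intermediate
21 | methyl 2-[(2R,4aS,7S,8R)-8-hydroxy-4a,8-dimethyl-7-{[(2Z)-2-methylbut-2-enoyl]oxy}-2,3,4,4a,5,6,7,8-octahydronaphthalen-2-yl]prop-2-enoate | C=C(C(=O)OC)[C@H]1C=C2[C@](C)(CC[C@H](OC(=O)/C(C)=C\C)[C@]2(C)O)CC1 | target

## Step count and least certain steps

Total step count: 11. Longest linear sequence: 10 steps (steps 2 to 11, from 3 and 4 to 21); step 1 supplies 2 for step 4.

**Step 9 (key step).**
- Risk: loss of regiocontrol (shift of C2 in place of C5), reaction through the unchelated rotamer with erosion of the C4 configuration, or ionisation of the tertiary allylic C–O bond under the Lewis acid.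
- Fallback (sets out from 13, returns at 18): ring A is built by a carbenoid ring enlargement and the C4 oxygen is delivered from the C3 hydroxyl. Ethylidene transfer (Et2Zn, CH3CHI2, Furukawa-type cyclopropanation) to the enol ether bond of 13 would give the siloxycyclopropane F1. FeCl3 in DMF should open it to the ring-enlarged β-chloro ketone F2, and NaOAc in MeOH should eliminate HCl to the conjugated 4-methyl enone F3. Luche reduction should give the equatorial allylic alcohol F4. VO(acac)2 and t-BuOOH should epoxidise syn to that hydroxyl, on the face of the angular methyl, to the epoxy alcohol F5. Ti(OiPr)4 should then isomerise this 2,3-epoxy alcohol by hydroxyl-directed opening of the distal C5–O bond with loss of a C6 proton, giving 18.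

**Step 2.**
- Risk: insufficient enantiofacial control on a five-membered enone with a functionalised Grignard reagent carried in THF, and incomplete O-silylation of the magnesium enolate.
- Fallback (sets out from 5, returns at 7): the roles of the two substituents are reversed. Addition of 5 to 3-ethoxycyclopent-2-en-1-one would give the 1,2-adduct F6, which on mild acid work-up transposes to the enone F7 (Stork–Danheiser sequence). Copper-catalysed asymmetric conjugate addition of MeMgBr with the appropriate ligand enantiomer, then Me3SiCl, would pass through the same enolate 6 to 7.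

**Step 6.**
- Risk: protodesilylation of the electron-poor allylsilane before cyclisation, 1,2-addition to the carbonyl giving a bridged carbinol, weak diastereocontrol at C7, or hydrolysis of the enol ether during isolation.
- Fallback (sets out from 12, returns at 13): stoichiometric TiCl4 in CH2Cl2 at −78 °C with aqueous work-up would give the saturated ketone F8. Silylation under equilibrating conditions (Me3SiI, (Me3Si)2NH) should then give the more substituted enol ether 13.

**Step 8.**
- Risk: competing attack on the acrylate or ester, removal of the C7 proton with migration of the exocyclic alkene into conjugation or epimerisation at C7, and incomplete face selectivity at C3.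
- Fallback (sets out from 14, returns at 16): a less basic acetylide is used as the acyl anion equivalent. HC≡CMgBr with CeCl3 in THF would give the ethynyl carbinol F9, and Markovnikov hydration with catalytic Ph3PAuNTf2 in wet dioxane would give 16.

**Step 11.**
- Risk: Z-to-E isomerisation of the activated acid, or sluggish acylation of the secondary hydroxyl next to the fully substituted C4.
- Fallback (sets out from 18, returns at 21): the Z-alkene is built on the ester instead of being transferred. Esterification with 2-[bis(2,2,2-trifluoroethoxy)phosphoryl]propanoic acid (DCC, catalytic DMAP) would give the phosphonate ester F10. Still–Gennari olefination with acetaldehyde (KHMDS, 18-crown-6, THF, −78 °C) should then give 21.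

## Further compounds

F1 | step 9 | siloxycyclopropane from ethylidene transfer across C3=C5 of 13 (C7 and C10 as in 13) | C=C(C(=O)OC)[C@H]1CC23C(C)C2(O[Si](C)(C)C)CC[C@]3(C)CC1
F2 | step 9 | methyl 2-[(2R,4aS)-8a-chloro-4a,8-dimethyl-7-oxodecahydronaphthalen-2-yl]prop-2-enoate | C=C(C(=O)OC)[C@H]1CC2(Cl)C(C)C(=O)CC[C@]2(C)CC1
F3 | step 9 | methyl 2-[(2R,4aS)-4a,8-dimethyl-7-oxo-1,2,3,4,4a,5,6,7-octahydronaphthalen-2-yl]prop-2-enoate | C=C(C(=O)OC)[C@H]1CC2=C(C)C(=O)CC[C@]2(C)CC1
F4 | step 9 | methyl 2-[(2R,4aS,7S)-7-hydroxy-4a,8-dimethyl-1,2,3,4,4a,5,6,7-octahydronaphthalen-2-yl]prop-2-enoate | C=C(C(=O)OC)[C@H]1CC2=C(C)[C@@H](O)CC[C@]2(C)CC1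
F5 | step 9 | C4–C5 epoxide of F4, oxirane cis to the C3 hydroxyl and to the angular methyl | C=C(C(=O)OC)[C@H]1C[C@]23O[C@@]2(C)[C@@H](O)CC[C@]3(C)CC1
F6 | step 2 | 1-[2-(1,3-dioxolan-2-yl)ethyl]-3-ethoxycyclopent-2-en-1-ol | CCOC1=CC(O)(CCC2OCCO2)CC1
F7 | step 2 | 3-[2-(1,3-dioxolan-2-yl)ethyl]cyclopent-2-en-1-one | O=C1C=C(CCC2OCCO2)CC1
F8 | step 6 | methyl 2-[(5R,7aS)-7a-methyl-3-oxooctahydro-1H-inden-5-yl]prop-2-enoate | C=C(C(=O)OC)[C@H]1CC2C(=O)CC[C@]2(C)CC1
F9 | step 8 | methyl 2-[(3R,5R,7aS)-3-ethynyl-3-hydroxy-7a-methyl-2,3,5,6,7,7a-hexahydro-1H-inden-5-yl]prop-2-enoate | C=C(C(=O)OC)[C@H]1C=C2[C@](C)(CC[C@@]2(O)C#C)CC1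
F10 | step 11 | 2-[bis(2,2,2-trifluoroethoxy)phosphoryl]propanoate ester of 18 at the secondary hydroxyl | C=C(C(=O)OC)[C@H]1C=C2[C@](C)(CC[C@H](OC(=O)C(C)P(=O)(OCC(F)(F)F)OCC(F)(F)F)[C@]2(C)O)CC1
A1 | alternative 1 | methyl 2-[(2R,4aR)-4a-methyl-8-[(trimethylsilyl)oxy]-1,2,3,4,4a,5,6,7-octahydronaphthalen-2-yl]prop-2-enoate | C=C(C(=O)OC)[C@H]1CC2=C(O[Si](C)(C)C)CCC[C@]2(C)CC1
A2 | alternative 1 | methyl 5-[(1R)-1-methyl-2-methylidene-3-oxocyclohexyl]-2-[(trimethylsilyl)methyl]pent-2-enoate | C=C1C(=O)CCC[C@]1(C)CCC=C(C[Si](C)(C)C)C(=O)OC
A3 | alternative 1 | methyl 2-[(2R,4aR)-4a-methyl-8-oxo-2,3,4,4a,5,6,7,8-octahydronaphthalen-2-yl]prop-2-enoate | C=C(C(=O)OC)[C@H]1C=C2C(=O)CCC[C@]2(C)CC1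
A4 | alternative 2 | methyl 2-[(2R,4aS,7S,8R)-7,8-dihydroxy-4a,8-dimethyl-2,3,4,4a,5,6,7,8-octahydronaphthalen-2-yl]prop-2-enoate | C=C(C(=O)OC)[C@H]1C=C2[C@](C)(CC[C@H](O)[C@]2(C)O)CC1
A5 | alternative 2 | methyl (9S,10R)-9,10-dihydroxy-10-methyl-6-methylidene-2-[(phenylsulfonyl)methyl]dodec-2-en-11-ynoate | C#C[C@@](C)(O)[C@@H](O)CCC(=C)CCC=C(CS(=O)(=O)c1ccccc1)C(=O)OC
A6 | alternative 3 | (1R,4aS,7R)-1-hydroxy-1,4a-dimethyl-7-(prop-1-en-2-yl)-3,4,4a,5,6,7-hexahydronaphthalen-2(1H)-one | C=C(C)[C@H]1C=C2[C@](C)(CCC(=O)[C@]2(C)O)CC1
A7 | alternative 3 | 3-[(1S,4R)-2-acetyl-1-methyl-4-(prop-1-en-2-yl)cyclohex-2-en-1-yl]propanal | CC(=O)C1=C[C@H](C(C)=C)CC[C@@]1(C)CCC=O
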